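Retrosynthesis: the five O-protecting groups are put back first; the pyranone ring of flavone 1 is then cut at O1–C2 and C2–C3 into a biaryl benzoic acid and an o-hydroxyacetophenone; ring B of flavone 1 is cut at C1'–C2' and C3'–C4' (CO2 re-added across C1'/C4') into a 2-pyrone and an 8-ethynylflavone; last comes the C8''–C(sp) bond.
Enabling feature: in ring B of flavone 1 the oxygen-bearing C4' is para to C1' (which holds C2 of flavone 1) and ortho to C3' (bound to C8'' of flavone 2); a 3-alkoxy-2-pyrone-6-carboxylate already has O–C3 and C6–CO2R in that 1,4 relation (C3→C4', C4→C5', C5→C6', C6→C1', ester carbon→C2), and an alkyne on C8'' supplies C3' and C2'.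
Forward order: the three rings of flavone 2 come intact from apigenin; ring B of flavone 1 is built in step 9; the pyranone ring of flavone 1 closes in step 14 onto ring A of flavone 1, which comes from 2,6-dimethoxytoluene.
Stereochemistry: the target has no stereocentre; the four stereocentres of galactaric acid are erased in step 1.
Protection: benzyl on O4', O7'' and O4''', methyl on the two peri oxygens O5 and O5''; one BCl3 step removes all five and keeps the 7-OMe.

Key step: step 9

Assumption: the C3'–C8'' biaryl axis is drawn without configuration, so it is treated as stereochemically undefined and no atropselective control is planned.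

Step 1
Reactants: 1 galactaric acid
Product: 2 sodium 3-acetoxy-2-oxo-2H-pyran-6-carboxylate
Conditions: Ac2O, NaOAc, 100 °C
Reagents that add atoms: acetic anhydride, CC(=O)OC(C)=O (acetyl group); sodium acetate, CC(=O)[O-].[Na+] (sodium counter-ion)
Why: Acetic anhydride dehydration of a C6 aldaric acid (peracetylation, lactonisation, two β-eliminations of acetic acid) is the established entry to 3-acyloxy-2-pyrone-6-carboxylate salts, and all four stereocentres are removed, so their configuration is irrelevant.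

Step 2
Reactants: 2 sodium 3-acetoxy-2-oxo-2H-pyran-6-carboxylate
Product: 3 methyl 3-hydroxy-2-oxo-2H-pyran-6-carboxylate
Conditions: HCl (1.25 M in MeOH), reflux
Reagents that add atoms: methanol, CO
Why: Fischer esterification of the liberated acid and acid-catalysed transesterification of the enol acetate run under the same conditions, and the 2-pyranone ring, as in coumalic acid, should survive methanolic acid.

Step 3
Reactants: 3 methyl 3-hydroxy-2-oxo-2H-pyran-6-carboxylate
Product: 4 methyl 3-(benzyloxy)-2-oxo-2H-pyran-6-carboxylate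
Conditions: BnBr, K2CO3, DMF, rt
Reagents that add atoms: benzyl bromide, BrCc1ccccc1
Why: Williamson O-alkylation of the acidic enolic 3-hydroxyl, the only OH present, needs only a mild carbonate base.

Step 4
Reactants: 5 apigenin
Product: 6 7,4'-di-O-benzylapigenin (7-benzyloxy-2-(4-benzyloxyphenyl)-5-hydroxy-4H-chromen-4-one)
Conditions: BnBr (2.2 equiv), K2CO3, DMF, rt
Reagents that add atoms: benzyl bromide, BrCc1ccccc1
Why: Williamson etherification is selective for the 7- and 4'-phenols because the 5-OH is hydrogen-bonded to the C4 carbonyl and far less nucleophilic.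

Step 5
Reactants: 6 7,4'-di-O-benzylapigenin
Product: 7 7,4'-di-O-benzyl-5-O-methylapigenin
Conditions: Me2SO4, K2CO3, acetone, reflux
Reagents that add atoms: dimethyl sulfate, COS(=O)(=O)OC
Why: Forcing Williamson methylation (excess dimethyl sulfate, refluxing acetone) overcomes the chelation of the 5-OH, the only free hydroxyl left.

Step 6
Reactants: 7 7,4'-di-O-benzyl-5-O-methylapigenin
Product: 8 8-iodo-7,4'-di-O-benzyl-5-O-methylapigenin
Conditions: I2, CF3CO2Ag, CH2Cl2, 0 °C → rt
Reagents that add atoms: iodine, II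
Why: Silver-assisted electrophilic aromatic iodination of fully O-alkylated 5,7-dioxygenated flavones is expected at C8 (a free 5-OH, which would steer the electrophile to C6, is absent), and ring A of flavone 2 is far more electron-rich than the 4-benzyloxyphenyl ring.

Step 7
Reactants: 8 8-iodo-7,4'-di-O-benzyl-5-O-methylapigenin
Product: 9 8-[(trimethylsilyl)ethynyl]-7,4'-di-O-benzyl-5-O-methylapigenin
Conditions: TMS-acetylene, PdCl2(PPh3)2, CuI, Et3N, DMF, 60 °C
Reagents that add atoms: ethynyltrimethylsilane, C#C[Si](C)(C)C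
Why: Sonogashira coupling of an electron-rich aryl iodide is reliable, and because both flanking oxygens are alkylated the product cannot cyclise to a benzofuran.

Step 8
Reactants: 9 8-[(trimethylsilyl)ethynyl]-7,4'-di-O-benzyl-5-O-methylapigenin
Product: 10 8-ethynyl-7,4'-di-O-benzyl-5-O-methylapigenin
Conditions: K2CO3 (cat.), MeOH/THF, rt
Reagents that add atoms: none
Why: Base-catalysed methanolysis of the C(sp)–Si bond (protodesilylation) is fast and leaves the ethers and the flavone untouched.

Step 9
Reactants: 4 methyl 3-(benzyloxy)-2-oxo-2H-pyran-6-carboxylate; 10 8-ethynyl-7,4'-di-O-benzyl-5-O-methylapigenin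
Product: 12 methyl 4-(benzyloxy)-3-[7-(benzyloxy)-2-(4-benzyloxyphenyl)-5-methoxy-4-oxo-4H-chromen-8-yl]benzoate, via bridged bicyclic lactone 11 (not isolated)
Conditions: 3 equiv of 4, BHT (cat.), 1,2-dichlorobenzene, 180 °C, sealed tube
Reagents that add atoms: none
Why: Proposed new method: the electron-poor pyrone 4 (diene C3=C4–C5=C6) and the electron-rich arylalkyne 10 should undergo an asynchronous, inverse-demand [4+2] cycloaddition to the 2-oxabicyclo[2.2.2]octadienone 11, which at this temperature extrudes CO2 by retro-[4+2] and aromatises to ring B of flavone 1. The closest known reaction type is the thermal Diels–Alder/decarboxylation of 2-pyrones (coumalates and 3-oxygenated 2-pyrones) with terminal arylalkynes giving biaryl benzoates; a 3-alkoxy-2-pyrone-6-carboxylate combined with a di-ortho-substituted flavon-8-yl alkyne has not been shown. The ring closes by intermolecular [4+2] annulation, four carbons from the pyrone (C3 to C6) and two from the alkyne, so that C1'–C2' and C3'–C4' form in the same operation and no aryl–aryl coupling is needed. No stereocentre results, since the two bridgehead centres of 11 disappear with CO2 and the biaryl axis is not a defined stereo element of the target. The step needs regiocontrol: the terminal alkyne carbon (the nucleophilic end of an aryl-conjugated alkyne, the developing positive charge being held by the trioxygenated ring A of flavone 2) must bond to pyrone C6 and the aryl-bearing carbon to C3. This should be secured by C6 being the electrophilic terminus of the 2-pyranone (delta to the lactone carbonyl, carrying the ester and only the weakly donating acyloxy ring oxygen) while C3 is deactivated by its benzyloxy donor, and by the flavonyl group then sitting beside the small ether oxygen instead of the ester; the excess of inexpensive pyrone offsets its slow thermal decomposition.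

Step 10
Reactants: 12 methyl 4-(benzyloxy)-3-[7-(benzyloxy)-2-(4-benzyloxyphenyl)-5-methoxy-4-oxo-4H-chromen-8-yl]benzoate
Product: 13 4-(benzyloxy)-3-[7-(benzyloxy)-2-(4-benzyloxyphenyl)-5-methoxy-4-oxo-4H-chromen-8-yl]benzoic acid
Conditions: LiOH, THF/MeOH/H2O, rt; then aq. HCl
Reagents that add atoms: lithium hydroxide, [Li+].[OH-] (the hydroxyl oxygen of the acid)
Why: Saponification of an unhindered methyl benzoate is routine, 2-aryl-4H-chromen-4-ones tolerate dilute hydroxide at room temperature, and the benzyl and methyl ethers are inert.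

Step 11
Reactants: 14 2,6-dimethoxytoluene
Product: 16 3,5-dimethoxy-4-methylphenol, via aryl pinacol boronate 15 (not isolated)
Conditions: [Ir(OMe)(cod)]2 (cat.), dtbpy, B2pin2 (0.6 equiv), THF, 80 °C; then Oxone (KHSO5), acetone/H2O, rt
Reagents that add atoms: potassium peroxymonosulfate, [K+].[O-]S(=O)(=O)OO (the phenol oxygen); bis(pinacolato)diboron, CC1(C)OB(OC1(C)C)B1OC(C)(C)C(C)(C)O1 (the boryl group of 15 only, lost again on oxidation)
Why: Iridium-catalysed C–H borylation is sterically governed and should take the only C–H without an ortho substituent (C4, para to the methyl group), and oxidation of the C–B bond in the same flask then gives the phenol.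

Step 12
Reactants: 16 3,5-dimethoxy-4-methylphenol
Product: 17 1-(6-hydroxy-2,4-dimethoxy-3-methylphenyl)ethan-1-one
Conditions: Ac2O, BF3·OEt2, 70 °C; aq. work-up
Reagents that add atoms: acetic anhydride, CC(=O)OC(C)=O
Why: BF3-promoted Friedel–Crafts acylation ortho to the phenol can give only one regioisomer, because the para position is blocked by the methyl group and the two ortho positions are equivalent by symmetry.

Step 13
Reactants: 13 4-(benzyloxy)-3-[7-(benzyloxy)-2-(4-benzyloxyphenyl)-5-methoxy-4-oxo-4H-chromen-8-yl]benzoic acid; 17 1-(6-hydroxy-2,4-dimethoxy-3-methylphenyl)ethan-1-one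
Product: 18 2-acetyl-3,5-dimethoxy-4-methylphenyl 4-(benzyloxy)-3-[7-(benzyloxy)-2-(4-benzyloxyphenyl)-5-methoxy-4-oxo-4H-chromen-8-yl]benzoate
Conditions: EDC·HCl, DMAP, CH2Cl2, rt
Reagents that add atoms: none
Why: Steglich esterification should acylate the phenol of 17, the only alcohol or phenol in either partner, with DMAP transferring the acyl group to this hydrogen-bonded phenol.

Step 14
Reactants: 18 2-acetyl-3,5-dimethoxy-4-methylphenyl 4-(benzyloxy)-3-[7-(benzyloxy)-2-(4-benzyloxyphenyl)-5-methoxy-4-oxo-4H-chromen-8-yl]benzoate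
Product: 20 5,7-dimethoxy-6-methyl-2-{4-(benzyloxy)-3-[7-(benzyloxy)-2-(4-benzyloxyphenyl)-5-methoxy-4-oxo-4H-chromen-8-yl]phenyl}-4H-chromen-4-one, via 1,3-diketone 19 (not isolated)
Conditions: LiN(SiMe3)2 (3 equiv), THF, −78 → 0 °C; AcOH quench; then p-TsOH·H2O (cat.), toluene, 100 °C
Reagents that add atoms: none
Why: Baker–Venkataraman rearrangement (intramolecular Claisen acyl transfer from the ketone enolate through a six-membered transition state) followed by acid-catalysed cyclodehydration can only give the 5,7-dimethoxy-6-methyl pattern, because the sole free phenol of 19 is the one next to the aromatic C–H.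

Step 15
Reactants: 20 5,7-dimethoxy-6-methyl-2-{4-(benzyloxy)-3-[7-(benzyloxy)-2-(4-benzyloxyphenyl)-5-methoxy-4-oxo-4H-chromen-8-yl]phenyl}-4H-chromen-4-one
Product: 21 5-hydroxy-7-methoxy-6-methyl-2-{4-hydroxy-3-[5,7-dihydroxy-2-(4-hydroxyphenyl)-4-oxo-4H-chromen-8-yl]phenyl}-4H-chromen-4-one (6-methyl-7-O-methylamentoflavone, the target)
Conditions: BCl3 (excess), C6HMe5, CH2Cl2, −78 °C → rt; aq. work-up
Reagents that add atoms: none
Why: Lewis-acid ether cleavage with BCl3 and pentamethylbenzene as benzyl-cation scavenger should remove the three aryl benzyl ethers at low temperature and, on warming, the two methyl ethers peri to the C4 and C4'' carbonyls through six-membered boron chelates, while the non-chelated 7-OMe is not activated.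

**Compound list**
1 | galactaric acid (mucic acid, meso) | OC(=O)[C@H](O)[C@@H](O)[C@@H](O)[C@H](O)C(=O)O | starting material
2 | sodium 3-acetoxy-2-oxo-2H-pyran-6-carboxylate | CC(=O)Oc1ccc(C(=O)[O-])oc1=O.[Na+] | intermediate
3 | methyl 3-hydroxy-2-oxo-2H-pyran-6-carboxylate | COC(=O)c1ccc(O)c(=O)o1 | intermediate
4 | methyl 3-(benzyloxy)-2-oxo-2H-pyran-6-carboxylate | COC(=O)c1ccc(OCc2ccccc2)c(=O)o1 | intermediate
5 | apigenin | O=c1cc(-c2ccc(O)cc2)oc2cc(O)cc(O)c12 | starting material
6 | 7,4'-di-O-benzylapigenin | O=c1cc(-c2ccc(OCc3ccccc3)cc2)oc2cc(OCc3ccccc3)cc(O)c12 | intermediate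
7 | 7,4'-di-O-benzyl-5-O-methylapigenin | COc1cc(OCc2ccccc2)cc2oc(-c3ccc(OCc4ccccc4)cc3)cc(=O)c12 | intermediate
8 | 8-iodo-7,4'-di-O-benzyl-5-O-methylapigenin | COc1cc(OCc2ccccc2)c(I)c2oc(-c3ccc(OCc4ccccc4)cc3)cc(=O)c12 | intermediate
9 | 8-[(trimethylsilyl)ethynyl]-7,4'-di-O-benzyl-5-O-methylapigenin | COc1cc(OCc2ccccc2)c(C#C[Si](C)(C)C)c2oc(-c3ccc(OCc4ccccc4)cc3)cc(=O)c12 | intermediate
10 | 8-ethynyl-7,4'-di-O-benzyl-5-O-methylapigenin | C#Cc1c(OCc2ccccc2)cc(OC)c2c(=O)cc(-c3ccc(OCc4ccccc4)cc3)oc12 | intermediate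
11 | methyl 4-(benzyloxy)-5-[7-(benzyloxy)-2-(4-benzyloxyphenyl)-5-methoxy-4-oxo-4H-chromen-8-yl]-3-oxo-2-oxabicyclo[2.2.2]octa-5,7-diene-1-carboxylate (racemic bridged lactone) | COC(=O)C12C=CC(OCc3ccccc3)(C(=O)O1)C(=C2)c1c(OCc2ccccc2)cc(OC)c2c(=O)cc(-c3ccc(OCc4ccccc4)cc3)oc12 | intermediate
12 | methyl 4-(benzyloxy)-3-[7-(benzyloxy)-2-(4-benzyloxyphenyl)-5-methoxy-4-oxo-4H-chromen-8-yl]benzoate | COC(=O)c1ccc(OCc2ccccc2)c(-c2c(OCc3ccccc3)cc(OC)c3c(=O)cc(-c4ccc(OCc5ccccc5)cc4)oc23)c1 | intermediate
13 | 4-(benzyloxy)-3-[7-(benzyloxy)-2-(4-benzyloxyphenyl)-5-methoxy-4-oxo-4H-chromen-8-yl]benzoic acid | OC(=O)c1ccc(OCc2ccccc2)c(-c2c(OCc3ccccc3)cc(OC)c3c(=O)cc(-c4ccc(OCc5ccccc5)cc4)oc23)c1 | intermediate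
14 | 2,6-dimethoxytoluene | COc1cccc(OC)c1C | starting material
15 | 2-(3,5-dimethoxy-4-methylphenyl)-4,4,5,5-tetramethyl-1,3,2-dioxaborolane | COc1cc(B2OC(C)(C)C(C)(C)O2)cc(OC)c1C | intermediate
16 | 3,5-dimethoxy-4-methylphenol | COc1cc(O)cc(OC)c1C | intermediate
17 | 1-(6-hydroxy-2,4-dimethoxy-3-methylphenyl)ethan-1-one | CC(=O)c1c(O)cc(OC)c(C)c1OC | intermediate
18 | 2-acetyl-3,5-dimethoxy-4-methylphenyl ester of acid 13 | CC(=O)c1c(OC(=O)c2ccc(OCc3ccccc3)c(-c3c(OCc4ccccc4)cc(OC)c4c(=O)cc(-c5ccc(OCc6ccccc6)cc5)oc34)c2)cc(OC)c(C)c1OC | intermediate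
19 | 1-(6-hydroxy-2,4-dimethoxy-3-methylphenyl)-3-{4-(benzyloxy)-3-[7-(benzyloxy)-2-(4-benzyloxyphenyl)-5-methoxy-4-oxo-4H-chromen-8-yl]phenyl}propane-1,3-dione | COc1cc(O)c(C(=O)CC(=O)c2ccc(OCc3ccccc3)c(-c3c(OCc4ccccc4)cc(OC)c4c(=O)cc(-c5ccc(OCc6ccccc6)cc5)oc34)c2)c(OC)c1C | intermediate
20 | 5,7-dimethoxy-6-methyl-2-{4-(benzyloxy)-3-[7-(benzyloxy)-2-(4-benzyloxyphenyl)-5-methoxy-4-oxo-4H-chromen-8-yl]phenyl}-4H-chromen-4-one (protected biflavone) | COc1cc2oc(-c3ccc(OCc4ccccc4)c(-c4c(OCc5ccccc5)cc(OC)c5c(=O)cc(-c6ccc(OCc7ccccc7)cc6)oc45)c3)cc(=O)c2c(OC)c1C | intermediate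
21 | 6-methyl-7-O-methylamentoflavone (5,4',5'',7'',4'''-pentahydroxy-7-methoxy-6-methyl-3',8''-biflavone) | COc1cc2oc(-c3ccc(O)c(-c4c(O)cc(O)c5c(=O)cc(-c6ccc(O)cc6)oc45)c3)cc(=O)c2c(O)c1C | target

**Count and risks**
Total steps: 15. Longest linear sequence: 10 steps (apigenin 5 through steps 4–10 and 13–15 to 21). The pyrone arm (steps 1–3) and the acetophenone arm (steps 11–12) are side branches.

Steps most likely to fail:

1. Step 9 (proposed new method). The cycloaddition may proceed with the reverse orientation (aryl-bearing carbon to pyrone C6), or so slowly at the hindered alkyne that the pyrone is consumed by thermal decomposition first. The fallback is a Suzuki–Miyaura biaryl coupling, which is known chemistry for 8-iodoflavones. It sets out from iodide 8 and returns to the route at 12. Commercial methyl 3-bromo-4-hydroxybenzoate would be O-benzylated (BnBr, K2CO3, DMF) to methyl 4-(benzyloxy)-3-bromobenzoate F1. Miyaura borylation (B2pin2, PdCl2(dppf), KOAc, dioxane, 90 °C) should then give methyl 4-(benzyloxy)-3-(4,4,5,5-tetramethyl-1,3,2-dioxaborolan-2-yl)benzoate F2. Coupling of F2 with 8 (Pd(OAc)2, SPhos, K3PO4, toluene/H2O, 90 °C) should deliver 12. In that case steps 1–3, 7 and 8 are not needed.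

2. Step 15. Ether cleavage may stop short when partly deprotected boron chelates precipitate, benzyl cations may re-alkylate the phloroglucinol-type rings, or prolonged exposure may attack the 7-methyl ether. The fallback separates the two kinds of ether by different mechanisms. It sets out from 20 and returns at 21. Hydrogenolysis (H2, Pd/C, THF/MeOH, rt) should remove the three benzyl groups and give 5,5''-di-O-methyl-6-methyl-7-O-methylamentoflavone F3. Chelation-controlled demethylation of the two peri methoxy groups with AlCl3 in MeCN (60 °C) should then give 21.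

3. Step 14. The strong base may cleave the aryl ester back to its components or open the pyranone ring of flavone 2 instead of effecting acyl transfer, and the acid stage may cost benzyl ethers. The fallback builds the pyranone ring by the chalcone route. It sets out from acid 13 (with acetophenone 17) and returns at 20. The acid would be activated with iBuOCOCl and N-methylmorpholine (THF, −10 °C) as 4-(benzyloxy)-3-[7-(benzyloxy)-2-(4-benzyloxyphenyl)-5-methoxy-4-oxo-4H-chromen-8-yl]benzoic isobutyl carbonic anhydride F4, which NaBH4 in aqueous THF should reduce in the same flask to {4-(benzyloxy)-3-[7-(benzyloxy)-2-(4-benzyloxyphenyl)-5-methoxy-4-oxo-4H-chromen-8-yl]phenyl}methanol F5. Oxidation with MnO2 (CH2Cl2, rt) should give the corresponding benzaldehyde F6. Claisen–Schmidt condensation of this aldehyde with 17 (KOH, EtOH/THF, rt) should give the (E)-2'-hydroxychalcone F7. Oxidative cyclisation (I2 cat., DMSO, 120 °C) should then give 20.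

**Further compounds**
F1 | step 9 | methyl 4-(benzyloxy)-3-bromobenzoate | COC(=O)c1ccc(OCc2ccccc2)c(Br)c1
F2 | step 9 | methyl 4-(benzyloxy)-3-(4,4,5,5-tetramethyl-1,3,2-dioxaborolan-2-yl)benzoate | COC(=O)c1ccc(OCc2ccccc2)c(B2OC(C)(C)C(C)(C)O2)c1
F3 | step 15 | 5,5''-di-O-methyl-6-methyl-7-O-methylamentoflavone (4',7'',4'''-triol) | COc1cc2oc(-c3ccc(O)c(-c4c(O)cc(OC)c5c(=O)cc(-c6ccc(O)cc6)oc45)c3)cc(=O)c2c(OC)c1C
F4 | step 14 | 4-(benzyloxy)-3-[7-(benzyloxy)-2-(4-benzyloxyphenyl)-5-methoxy-4-oxo-4H-chromen-8-yl]benzoic isobutyl carbonic anhydride | CC(C)COC(=O)OC(=O)c1ccc(OCc2ccccc2)c(-c2c(OCc3ccccc3)cc(OC)c3c(=O)cc(-c4ccc(OCc5ccccc5)cc4)oc23)c1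
F5 | step 14 | {4-(benzyloxy)-3-[7-(benzyloxy)-2-(4-benzyloxyphenyl)-5-methoxy-4-oxo-4H-chromen-8-yl]phenyl}methanol | OCc1ccc(OCc2ccccc2)c(-c2c(OCc3ccccc3)cc(OC)c3c(=O)cc(-c4ccc(OCc5ccccc5)cc4)oc23)c1
F6 | step 14 | 4-(benzyloxy)-3-[7-(benzyloxy)-2-(4-benzyloxyphenyl)-5-methoxy-4-oxo-4H-chromen-8-yl]benzaldehyde | O=Cc1ccc(OCc2ccccc2)c(-c2c(OCc3ccccc3)cc(OC)c3c(=O)cc(-c4ccc(OCc5ccccc5)cc4)oc23)c1
F7 | step 14 | (E)-1-(6-hydroxy-2,4-dimethoxy-3-methylphenyl)-3-{4-(benzyloxy)-3-[7-(benzyloxy)-2-(4-benzyloxyphenyl)-5-methoxy-4-oxo-4H-chromen-8-yl]phenyl}prop-2-en-1-one | COc1cc(O)c(C(=O)/C=C/c2ccc(OCc3ccccc3)c(-c3c(OCc4ccccc4)cc(OC)c4c(=O)cc(-c5ccc(OCc6ccccc6)cc5)oc34)c2)c(OC)c1C
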